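Ring A of the trans-decalin (C1–C5, C10) is read as a Prins retron, because the C1 carbinol and the C3 chloride are 1,3-related, and the quaternary C10 carrying C1 is read as the terminus of a 1,2-shift. In the key step SnCl4 ionises a tertiary chloride at C10 of a seven-membered ring in which C1 (as silyl ether) still lies between C5 and C10: C5 migrates to C10 (ring contraction, ring B) and the C1 silyloxocarbenium is trapped by the C4 vinyl group and chloride (ring A). The precursor is a lactone-fused cycloheptadiene chlorohydrin ether, built by Cu-catalysed allylic substitution and a Rh-carbenoid cyclopropanation/Cope cascade.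

Key step: step 13

Remark (assumption): locants are those of the decalin target and are kept for all intermediates (ring A = C1 CHOH, C2, C3 CHCl, C4, C5, C10; ring B = C5–C10; C11/C12 = formyl carbons on C9/C8). The target is taken as the open hydroxy dialdehyde as drawn.

Step 1
Reactants: 1 geraniol; 2 diethyl chlorophosphate
Product: 3 geranyl diethyl phosphate
Conditions: pyridine, DMAP (cat.), CH2Cl2, 0 °C to rt
Reagents that add atoms: diethyl chlorophosphate, CCOP(=O)(Cl)OCC
Why: O-Phosphorylation of the primary allylic alcohol (no stereocentre formed) installs the leaving group needed for copper-catalysed SN2′ substitution.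

Step 2
Reactants: 4 (2E)-3-methylpent-2-en-4-yn-1-ol; 5 tert-butyldimethylsilyl chloride
Product: 6 TBS ether of the enynol
Conditions: imidazole, CH2Cl2, 0 °C to rt
Reagents that add atoms: tert-butyldimethylsilyl chloride, CC(C)(C)[Si](C)(C)Cl
Why: Standard silylation masks the hydroxyl so that the terminal alkyne can be hydroaluminated; no stereocentre is formed.

Step 3
Reactants: 6 TBS ether of the enynol; 3 geranyl diethyl phosphate
Product: 8 silyl ether of the (6R)-trienol, via dienylalane 7 (not isolated)
Conditions: i) DIBAL-H (1.0 equiv), hexanes, 55 °C; ii) 3, CuCl2·2H2O (2 mol %), chiral sulfonate-bearing NHC–Ag complex (1 mol %, enantiomer giving the drawn centre), THF, −15 °C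
Reagents that add atoms: none
Why: syn-Hydroalumination gives the (E)-alkenylalane, and NHC–Cu-catalysed enantioselective allylic substitution (SN2′) on the E-trisubstituted phosphate forms the C4–C5 bond and the quaternary C4 centre, whose sense is set by the catalyst enantiomer.

Step 4
Reactants: 8 silyl ether of the (6R)-trienol
Product: 9 (2E,4E,6R)-3,6,10-trimethyl-6-vinylundeca-2,4,9-trien-1-ol
Conditions: TBAF, THF, 0 °C
Reagents that add atoms: none
Why: Fluoride-mediated desilylation frees the allylic alcohol without touching the skipped polyene or the quaternary centre.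

Step 5
Reactants: 9 trienol; 10 but-3-enoic acid
Product: 11 trienyl but-3-enoate
Conditions: DCC, DMAP (5 mol %), CH2Cl2, −20 to 0 °C
Reagents that add atoms: but-3-enoic acid, C=CCC(=O)O
Why: Steglich esterification at low temperature attaches the future carbenoid unit (C6–C8, C12) without isomerising the β,γ-unsaturated acid.

Step 6
Reactants: 11 trienyl but-3-enoate; 12 4-acetamidobenzenesulfonyl azide
Product: 13 trienyl 2-diazobut-3-enoate
Conditions: DBU, MeCN, 0 °C; used at once
Reagents that add atoms: 4-acetamidobenzenesulfonyl azide, CC(=O)Nc1ccc(cc1)S(=O)(=O)N=[N+]=[N-]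
Why: Regitz diazo transfer to the doubly activated allylic/α-ester methylene should give the vinyldiazoacetate; no stereocentre is involved.

Step 7
Reactants: 13 trienyl 2-diazobut-3-enoate
Product: 15 lactone-fused cyclohepta-1,4-diene, via divinylcyclopropane lactone 14 (not isolated)
Conditions: Rh2(S-DOSP)4 (1 mol %; antipode if required for the drawn sense), hexanes/CH2Cl2, −40 °C to rt
Reagents that add atoms: none
Why: Intramolecular Rh-vinylcarbenoid cyclopropanation of the (2E) allylic alkene gives the cis-divinylcyclopropane, which undergoes a boat Cope rearrangement (formal [4+3]); C9 follows from the catalyst-controlled face of cyclopropanation and C5 from the stereospecific Cope step of the E alkene, cis to the C9 CH2O group.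

Step 8
Reactants: 15 lactone-fused cyclohepta-1,4-diene; 16 N,O-dimethylhydroxylamine hydrochloride
Product: 17 hydroxy Weinreb amide
Conditions: Me3Al, CH2Cl2, 0 °C to rt
Reagents that add atoms: N,O-dimethylhydroxylamine hydrochloride, CNOC.Cl
Why: Aluminium-amide aminolysis of the lactone (Weinreb amide formation) frees the C11 hydroxyl as a directing group and keeps C7=C8 electron-poor; no stereocentre changes.

Step 9
Reactants: 17 hydroxy Weinreb amide; 18 tert-butyl hydroperoxide
Product: 19 syn-epoxy alcohol
Conditions: VO(acac)2 (5 mol %), t-BuOOH (1.5 equiv), CH2Cl2, 0 °C to rt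
Reagents that add atoms: tert-butyl hydroperoxide, CC(C)(C)OO
Why: Vanadium-catalysed hydroxyl-directed epoxidation should deliver oxygen to the homoallylic C1=C10 alkene on the face of the CH2OH group and leave the isopropylidene, vinyl and conjugated alkenes untouched.

Step 10
Reactants: 19 syn-epoxy alcohol
Product: 20 epoxy lactone
Conditions: NaH (10 mol %), THF, 0 °C
Reagents that add atoms: none
Why: Alkoxide attack on the Weinreb amide (5-exo-trig translactonisation) restores the lactone, masking the C11 oxygen and removing a nucleophilic amide carbonyl before cationic chemistry.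

Step 11
Reactants: 20 epoxy lactone; 21 pyridinium chloride
Product: 22 chlorohydrin lactone
Conditions: pyridinium chloride (1.5 equiv), CH2Cl2, 0 °C to rt
Reagents that add atoms: pyridinium chloride, c1cc[nH+]cc1.[Cl-]
Why: Acid-mediated epoxide opening by chloride at the tertiary C10 with inversion (anti chlorohydrin) puts the leaving group on the face opposite to the C9 and C5 substituents, and pyridinium is too weak an acid to hydrochlorinate the alkenes.

Step 12
Reactants: 22 chlorohydrin lactone; 23 triethylsilyl trifluoromethanesulfonate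
Product: 24 chlorohydrin TES ether
Conditions: 2,6-lutidine, CH2Cl2, −78 °C
Reagents that add atoms: triethylsilyl trifluoromethanesulfonate, CC[Si](CC)(CC)OS(=O)(=O)C(F)(F)F
Why: Silylation of the hindered C1 hydroxyl blocks re-closure to the epoxide, keeps oxygen as a push group that cannot deliver chloride, and protects C1–O for the end game.

Step 13
Reactants: 24 chlorohydrin TES ether
Product: 26 silyl-protected chloro decalin lactone, via silyloxocarbenium pentachlorostannate 25 (not isolated)
Conditions: SnCl4 (2.2 equiv), 2,6-di-tert-butyl-4-methylpyridine (0.5 equiv), CH2Cl2, −78 to −30 °C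
Reagents that add atoms: none
Why: SnCl4 abstracts the tertiary chloride at C10 while the antiperiplanar C1–C5 ring bond migrates to C10, pushed by the silyl-ether oxygen, to give silyloxocarbenium 25; the vinyl group on C4 then attacks C1 and SnCl5− returns chloride to C3, so the step is formally an isomerisation. The closest known types are the Tiffeneau-type semipinacol ring contraction of halohydrin derivatives and the Lewis-acid (silyl-)Prins cyclisation with halide termination, run in tandem as in epoxide-rearrangement/Prins sequences. Ring B is closed by the 1,2-alkyl shift (7→6 ring contraction, C5 bonds to C10) and ring A by 6-endo-trig attack of the terminal alkene carbon C2 on the exocyclic oxocarbenium through a chair transition state. C10 is set by inversion (C5 enters anti to the leaving chloride) with retention at C5, which fixes the trans ring fusion; C1 takes its oxygen axial because the equatorial alternative suffers a syn-pentane clash with the C9 lactone CH2; C3 receives chloride anti to the new C1–C2 bond, i.e. equatorial; the C4 methyl is axial by the preset C4/C5 configurations. The step needs alkyl over hydride migration and closure by the vinyl group rather than the isopropylidene alkene: the first is secured by the antiperiplanar ring bond, the second by a six-membered chair against a seven-membered alternative, with the hindered pyridine scavenging acid.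

Step 14
Reactants: 26 silyl-protected chloro decalin lactone
Product: 27 silyl-protected 11,12-diol
Conditions: DIBAL-H (4.5 equiv), CH2Cl2, −78 to 0 °C; Rochelle salt work-up
Reagents that add atoms: none
Why: Hydride reduction of the α-alkylidene γ-lactone gives the allylic/primary 1,4-diol without touching the hindered secondary chloride or the silyl ether; no stereocentre changes.

Step 15
Reactants: 27 silyl-protected 11,12-diol
Product: 28 silyl-protected dialdehyde
Conditions: (COCl)2, DMSO, CH2Cl2, −78 °C; then Et3N, −78 to −40 °C
Reagents that add atoms: none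
Why: Swern oxidation activates both primary alcohols at once, so no lactol stage intervenes, and the cold amine quench should leave the C9 centre unepimerised.

Step 16
Reactants: 28 silyl-protected dialdehyde
Product: 29 target (3β-chloro-1α-hydroxy dialdehyde)
Conditions: HF·pyridine, pyridine, THF, 0 °C
Reagents that add atoms: none
Why: Buffered fluoride desilylation frees the axial C1 hydroxyl, which is geometrically unable to lactolise with the C9β formyl group, under conditions mild enough for the enedial.

Compound list
1 | geraniol, (2E)-3,7-dimethylocta-2,6-dien-1-ol | CC(C)=CCC/C(C)=C/CO | starting material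
2 | diethyl chlorophosphate | CCOP(=O)(Cl)OCC | starting material
3 | geranyl diethyl phosphate | CC(C)=CCC/C(C)=C/COP(=O)(OCC)OCC | intermediate
4 | (2E)-3-methylpent-2-en-4-yn-1-ol | C#C/C(C)=C/CO | starting material
5 | tert-butyldimethylsilyl chloride | CC(C)(C)[Si](C)(C)Cl | starting material
6 | tert-butyldimethyl{[(2E)-3-methylpent-2-en-4-yn-1-yl]oxy}silane | C#C/C(C)=C/CO[Si](C)(C)C(C)(C)C | intermediate
7 | [(1E,3E)-5-(tert-butyldimethylsilyloxy)-3-methylpenta-1,3-dien-1-yl]diisobutylalane | CC(C)C[Al](CC(C)C)/C=C/C(C)=C/CO[Si](C)(C)C(C)(C)C | intermediate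
8 | tert-butyldimethylsilyl ether of (2E,4E,6R)-3,6,10-trimethyl-6-vinylundeca-2,4,9-trien-1-ol | CC(C)=CCC[C@](C)(C=C)/C=C/C(C)=C/CO[Si](C)(C)C(C)(C)C | intermediate
9 | (2E,4E,6R)-3,6,10-trimethyl-6-vinylundeca-2,4,9-trien-1-ol | CC(C)=CCC[C@](C)(C=C)/C=C/C(C)=C/CO | intermediate
10 | but-3-enoic acid | C=CCC(=O)O | starting material
11 | (2E,4E,6R)-3,6,10-trimethyl-6-vinylundeca-2,4,9-trien-1-yl but-3-enoate | CC(C)=CCC[C@](C)(C=C)/C=C/C(C)=C/COC(=O)CC=C | intermediate
12 | 4-acetamidobenzenesulfonyl azide | CC(=O)Nc1ccc(cc1)S(=O)(=O)N=[N+]=[N-] | starting material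
13 | (2E,4E,6R)-3,6,10-trimethyl-6-vinylundeca-2,4,9-trien-1-yl 2-diazobut-3-enoate | CC(C)=CCC[C@](C)(C=C)/C=C/C(C)=C/COC(=O)C(=[N+]=[N-])C=C | intermediate
14 | 3-oxabicyclo[3.1.0]hexan-2-one with 1-vinyl, 6-methyl and 6-[(1E,3R)-3,7-dimethyl-3-vinylocta-1,6-dien-1-yl]; vinyl and dienyl cis on the cyclopropane, anti to the lactone | CC(C)=CCC[C@](C)(C=C)/C=C/[C@]1(C)[C@H]2COC(=O)[C@@]12C=C | intermediate
15 | (3aR,6R)-6-[(3R)-3,7-dimethylocta-1,6-dien-3-yl]-4-methyl-3,3a,6,7-tetrahydro-1H-cyclohepta[c]furan-1-one (lactone CH2O at C9 and side chain at C5 cis) | CC(C)=CCC[C@](C)(C=C)[C@@H]1CC=C2C(=O)OC[C@@H]2C(C)=C1 | intermediate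
16 | N,O-dimethylhydroxylamine hydrochloride | CNOC.Cl | starting material
17 | (4R,7R)-4-[(3R)-3,7-dimethylocta-1,6-dien-3-yl]-7-(hydroxymethyl)-N-methoxy-N,6-dimethylcyclohepta-1,5-diene-1-carboxamide | CC(C)=CCC[C@](C)(C=C)[C@@H]1CC=C(C(=O)N(C)OC)[C@H](CO)C(C)=C1 | intermediate
18 | tert-butyl hydroperoxide | CC(C)(C)OO | starting material
19 | epoxide of 17 at the methyl-bearing ring alkene (C1–C10), oxygen on the face of the CH2OH group | CC(C)=CCC[C@](C)(C=C)[C@@H]1CC=C(C(=O)N(C)OC)[C@H](CO)[C@]2(C)O[C@H]12 | intermediate
20 | C1–C10 epoxide of lactone 15, oxygen syn to the lactone CH2O and to the C5 side chain | CC(C)=CCC[C@](C)(C=C)[C@@H]1CC=C2C(=O)OC[C@@H]2[C@]3(C)O[C@H]13 | intermediate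
21 | pyridinium chloride | c1cc[nH+]cc1.[Cl-] | starting material
22 | chlorohydrin lactone: tertiary chloride at C10 anti to the lactone CH2O and the C5 side chain, secondary alcohol at C1 syn to them | CC(C)=CCC[C@](C)(C=C)[C@@H]1CC=C2C(=O)OC[C@@H]2[C@@](C)(Cl)[C@@H]1O | intermediate
23 | triethylsilyl trifluoromethanesulfonate | CC[Si](CC)(CC)OS(=O)(=O)C(F)(F)F | starting material
24 | triethylsilyl ether of chlorohydrin lactone 22 | CC(C)=CCC[C@](C)(C=C)[C@@H]1CC=C2C(=O)OC[C@@H]2[C@@](C)(Cl)[C@@H]1O[Si](CC)(CC)CC | intermediate
25 | ring-contracted O-triethylsilyl oxocarbenium (C1) pentachlorostannate; cyclohexene ring B with lactone, C10 quaternary | CC(C)=CCC[C@](C)(C=C)[C@@H]1CC=C2C(=O)OC[C@@H]2[C@@]1(C)C=[O+][Si](CC)(CC)CC.Cl[Sn-](Cl)(Cl)(Cl)Cl | intermediate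
26 | trans-decalin lactone: 3β-chloro-1α-(triethylsilyloxy), 4β-methyl, 4α-(4-methylpent-3-enyl), 5α-H, 10β-methyl, Δ7, lactone C=O on C8 and O–CH2 on C9β | CC(C)=CCC[C@]1(C)[C@@H](Cl)C[C@H](O[Si](CC)(CC)CC)[C@]2(C)[C@H]3COC(=O)C3=CC[C@@H]12 | intermediate
27 | corresponding 11,12-diol (CH2OH on C9β and on C8), 1α-OTES, 3β-Cl | CC(C)=CCC[C@]1(C)[C@@H](Cl)C[C@H](O[Si](CC)(CC)CC)[C@]2(C)[C@@H](CO)C(CO)=CC[C@@H]12 | intermediate
28 | corresponding 11,12-dialdehyde, 1α-OTES, 3β-Cl | CC(C)=CCC[C@]1(C)[C@@H](Cl)C[C@H](O[Si](CC)(CC)CC)[C@]2(C)[C@@H](C=O)C(C=O)=CC[C@@H]12 | intermediate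
29 | target: 3β-chloro-1α-hydroxy trans-decalin 8,9-dicarbaldehyde (Δ7; 4β-methyl, 4α-(4-methylpent-3-enyl), 5α-H, 9β-CHO, 10β-methyl) | CC(C)=CCC[C@]1(C)[C@@H](Cl)C[C@H](O)[C@]2(C)[C@@H](C=O)C(C=O)=CC[C@@H]12 | target

Total step count: 16. Longest linear sequence: 15 steps (steps 1 and 3–16 from geraniol; step 2 is a one-step side branch).

Steps most likely to fail

Step 13. The C10 cation may undergo hydride shift or proton loss instead of C5 migration, the anti stereospecificity may erode through a free cation, or the Prins closure may stall or be diverted (attack by the isopropylidene alkene, syn delivery of chloride).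

Step 7. Facial control by the chiral rhodium carboxylate on this E-trisubstituted allylic alkene may be insufficient or mismatched with the C4 centre, and the vinyldiazo ester may be lost to pyrazole formation before the carbenoid forms. The fallback sets out from 9 and comes back at 15, replacing the vinylcarbenoid by a stable acceptor/acceptor carbenoid. Acetoacetylation of 9 with 2,2,6-trimethyl-4H-1,3-dioxin-4-one gives the β-keto ester F1, and diazo transfer with 12 gives the diazoacetoacetate F2. Cu(I)–bis(oxazoline)-catalysed intramolecular cyclopropanation gives the acetylcyclopropane lactone F3, whose diastereomers should be separable on the rigid bicycle. Kinetic enolisation with KHMDS and N-phenyltriflimide gives the enol triflate F4, and Pd-catalysed formate reduction of F4 unveils the vinyl group, i.e. divinylcyclopropane 14, which rearranges to 15.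

Step 9. Oxygen delivery may be slow or facially unselective because the directed face also carries the bulky C5 substituent, allowing background oxidation of the isopropylidene alkene. The fallback sets out from 17 and comes back at 19, replacing metal-directed epoxidation by covalent delivery. The C11 hydroxyl is converted with di-tert-butyl dicarbonate into the tert-butyl carbonate F5. Iodocarbonate cyclisation of F5 with IBr at −78 °C puts the carbonate oxygen on C10 from the CH2O face and iodine on C1 from the opposite face, giving the cyclic iodocarbonate F6. Methanolysis of F6 with K2CO3 frees the C10 alkoxide, which displaces iodide at C1 to give the same syn-epoxy alcohol 19.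

Further compounds
F1 | step 7 | (2E,4E,6R)-3,6,10-trimethyl-6-vinylundeca-2,4,9-trien-1-yl 3-oxobutanoate | CC(C)=CCC[C@](C)(C=C)/C=C/C(C)=C/COC(=O)CC(C)=O
F2 | step 7 | (2E,4E,6R)-3,6,10-trimethyl-6-vinylundeca-2,4,9-trien-1-yl 2-diazo-3-oxobutanoate | CC(C)=CCC[C@](C)(C=C)/C=C/C(C)=C/COC(=O)C(=[N+]=[N-])C(C)=O
F3 | step 7 | 1-acetyl analogue of cyclopropane lactone 14 | CC(C)=CCC[C@](C)(C=C)/C=C/[C@]1(C)[C@H]2COC(=O)[C@@]12C(C)=O
F4 | step 7 | enol triflate of F3 (1-[1-(trifluoromethylsulfonyloxy)vinyl] cyclopropane lactone) | CC(C)=CCC[C@](C)(C=C)/C=C/[C@]1(C)[C@H]2COC(=O)[C@@]12C(=C)OS(=O)(=O)C(F)(F)F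
F5 | step 9 | tert-butyl carbonate of hydroxy amide 17 | CC(C)=CCC[C@](C)(C=C)[C@@H]1CC=C(C(=O)N(C)OC)[C@H](COC(=O)OC(C)(C)C)C(C)=C1
F6 | step 9 | cyclic iodocarbonate: 1,3-dioxan-2-one spanning C11–O and C10–O, iodide at C1 anti to the C10 oxygen | CC(C)=CCC[C@](C)(C=C)[C@@H]1CC=C(C(=O)N(C)OC)[C@@H]2COC(=O)O[C@]2(C)[C@H]1I
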